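## Structural features

Dysidenone B consists of a trans-fused octalin and a 4-hydroxycyclopent-2-enone. Ring A is C4a, C5–C8, C8a with the trisubstituted C5=C6 alkene, ring B is C1–C4, C4a, C8a, and ring C is C1′–C5′. The two parts are joined only by one CH2 group between the quaternary C2 and C5′. Four decalin stereocentres are contiguous (C4a–C8a–C1–C2), and two of them (C4a, C2) are quaternary. The C1 and C4a methyl groups are 1,3-diaxial on one face and the C2 methyl is axial on the other, so the C1 configuration is contra-thermodynamic and cannot be reached by equilibration. Ring C holds two adjacent stereocentres, the tertiary carbinol C1′ (OH, CO2Me) and C5′ (H, CH2), with OH and CH2 trans. A freely rotating link separates them from C2, so the decalin cannot be expected to control them. The fragile parts are the β-hydroxy ketone of ring C (retro-aldol cleavage, epimerisation at C5′), its enol ether and ester, and the C5=C6 alkene (acid, electrophilic oxidants, hydrogenation). The real difficulty is the vicinal pair C1 (axial methyl) and C2 (quaternary, CH3 against CH2 link) beside the ring fusion, followed by the remote ring C centres. The key step uses the fact that C1 and C2 are neighbours in ring B with C4 two atoms beyond C2. If C1 is the α-carbon of a δ-lactone fused to ring A at C4a–C8a, and C2 is the end of an alkenyl group on the lactone carbinol carbon C4, then C1=C(O)–O–C4–C3=C2 is an allyl vinyl ether array. Its [3,3] shift makes C1–C2, closes ring B, and leaves a carboxyl group where the C1 methyl is needed.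

## Logic of the disconnections

**37 ⇒ 36.** The C5′–C1′ bond of ring C is cut (retro-aldol). C5′ is the only enolisable carbon of the chain and C1′, an α-keto ester carbonyl, is its most electrophilic site, so the closure can run in one direction only. The cut removes ring C and both of its stereocentres. The forward step must choose one face of C1′ without help from the decalin and must be mild enough to leave C5′ untouched afterwards.

**36 ⇒ 34.** No C–C bond is cut. The two keto groups C1′ and C4′ are folded back onto one oxygen as a furan. The furan stores the cis relation of C1′ and C4′, the methoxy group and the ester in a robust aromatic ring that tolerates cross-coupling. The forward oxidant must take the furan and spare C5=C6.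

**34 ⇒ 29 + 32.** The sp3–sp2 bond C5′–C4′ is cut. This avoids any substitution at the neopentyl link carbon and makes the endgame convergent. The forward step needs a hydroboration that touches only the vinyl group, followed by a B-alkyl cross-coupling.

**29 ⇒ 28 ⇒ 27 ⇒ 26.** The C5′=C(link) double bond is cut (Wittig), and the link carbon is returned to the protected alcohol level. C5′ enters as a one-carbon ylide, and the link carbon is the oxygenated carbon delivered by the key step. The aldehyde is hindered but cannot enolise, so nothing can epimerise.

**26 ⇒ 25 ⇒ 24 ⇒ 23 ⇒ 22.** No skeletal bond is cut. The C1 methyl is traced to a carboxyl group and C3–C4 to an alkene, which exposes a γ,δ-unsaturated acid. The price in the forward direction is a hydride displacement at a hindered axial CH2 and a reduction of the disubstituted alkene in the presence of the trisubstituted one.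

**22 ⇒ 19.** C1–C2 is cut and C4–O reconnected (retro-[3,3]). Ring B and the two hardest stereocentres disappear together. What remains is a bicyclic lactone whose stereocentres (C4, C4a, C8a) are of aldol/Michael type. The forward step requires the alkenyl group to be axial and anti to the angular methyl, and the alkene to be E.

**19 ⇒ 18 ⇒ 17.** The C5–CH3 bond is cut back to a ketone through its enol triflate. The ketone is the handle that built C4a. The forward steps must respect an allylic lactone.

**17 ⇒ 16 ⇒ 13 + 5.** The lactone C–O bond and the C4–C4a bond are cut (retro-aldol). This splits the molecule into ring A and the C2–C4 unit. The forward aldol must create quaternary C4a trans to the C8a side chain and must give one C4 epimer, which calls for a closed transition state and a regiodefined, ester-tolerant enolate.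

**13 ⇒ 12 ⇒ 10 ⇒ 8 + 7.** C8a–C1 is cut (retro-Michael), and an isopropenyl group is added retrosynthetically at C7. This lets a chiral-pool enone fix C8a, and with it every later centre of the decalin, without a resolution. The control group must leave before any other alkene is present.

**5 ⇒ 1, 7 ⇒ 6, 32 ⇒ 30.** These are functional group changes only: E-selective allylic oxidation, ketene acetal formation, and methoxylation followed by bromination.

## Other disconnections considered

**Alternative 1:** The cut removes C4a–C8a and C7–C8 together and opens both carbocycles to the trienone A1, (7E)-4,7,8-trimethyl-4-(triisopropylsilyloxymethyl)deca-1,7,9-trien-3-one. In the forward sense Et2AlCl would activate the vinyl ketone for an intramolecular Diels–Alder reaction to the octalone A2.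

- *In favour:* two rings, two C–C bonds and two stereocentres arise in one step from an open chain. Step 13 forms one ring and one bond, so this plan is better in bond-forming efficiency and in the step count to the bicyclic core. C8a of A2 is α to the ketone, so the trans fusion could be secured by equilibration, which makes it equal in reliability to the present setting of the fusion.
- *Against:* the reacting diene terminus C4a is fully substituted and carries an inward-pointing methyl group. This disfavours the s-cis conformer and asks a cycloaddition to make a quaternary centre. The only stereocentre of A1 must transmit its configuration to C4a across the tether by telling CH3 from CH2OSi, and it is itself an acyclic quaternary centre that needs its own asymmetric synthesis. The C1 ketone of A2, flanked by C2, must still become an axial methyl group against thermodynamics and with C5=C6 present.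
- *Comparison:* both key steps are concerted pericyclic reactions. The [3,3] route is longer, but it fixes C1 and C2 stereospecifically, which is the point Alternative 1 leaves open.

**Alternative 2:** The cut is C4′–C5′ in ring C. In the forward sense Bu3SnH and azobisisobutyronitrile would turn the selenoester A3 into an acyl radical that closes 5-exo onto C5′. The radical at the link carbon is then reduced, giving O-triethylsilyl dysidenone B, A4.

- *In favour:* the conditions are neutral, and C1′ is fixed and protected before ring closure, so retro-aldol scrambling is impossible. C5′ forms anti to the bulky silyloxy group, which is the OH/CH2 trans relation of 37. On ring C stereocontrol this plan is better than step 25.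
- *Against:* it says nothing about the decalin, so it complements the chosen key step more than it competes with it. A3 needs an enantiopure tertiary carbinol bearing two different alkenyl groups, joined through an E-alkene to the neopentyl C2. The α,β-unsaturated acyl radical can escape through ketene-type isomerisation or premature reduction. The closure must form a cyclopentenone that already contains a cis double bond. A deprotection and the removal of tin and selenium residues follow.
- *Comparison:* on step economy, the three steps from 29 to 37 are shorter than any foreseeable access to A3.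

**Alternative 3:** The cut is C4–C4a. In the forward sense KOtBu would convert the bromo phenol A5 into its phenoxide, whose methyl-bearing ortho carbon displaces the bromide to give the 2,4-dienone A6.

- *In favour:* ring A comes from a cheap arene, C4a and ring B arise together, and six-ring C-alkylation should beat eight-ring O-alkylation. The C5 carbonyl of A6 allows the same enol triflate/methyl coupling as in steps 11 and 12, so the two plans are equal on that point.
- *Against:* the vicinal C1/C2 pair must already be present in the open chain of A5, which moves the hardest problem to acyclic stereocontrol. The face of C4a depends only on chain conformation. A6 is prone to [4+2] dimerisation and to dienone–phenol rearrangement. Two ring A double bonds must still be removed or moved, and C8a–H set trans on a centre that is sp2 in A6.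
- *Comparison:* the ionic closure is simpler to run than a high-temperature rearrangement. The redox work after it, and the chain synthesis before it, make the route longer and less certain in stereochemistry.

Key step: step 13

Remark (numbering): C1–C8a are the decalin atoms (C1 = CH–CH3, C2 = quaternary carbon with the CH2 link, C4a = angular quaternary carbon) and are used for the same atoms in all precursors; C1′ (carbinol) to C5′ (CH) are the ring C atoms; α is the face of the C4a methyl group and β the opposite face.

Remark (ring size and source of chirality): ring A needs a six-membered enone, whose parent is 2-methylcyclohex-2-en-1-one, CC1=CCCCC1=O; the string CC1=CCCC1=O is 2-methylcyclopent-2-en-1-one and would lead to a hydrindane, so the route uses 8, the enantiopure 5-isopropenyl derivative of the six-membered enone; 1, 6, 8 and 30 are taken as purchasable.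

## Steps

Step 1
Reactants: 1 3-methylbut-2-enyl acetate
Product: 2 (E)-4-hydroxy-3-methylbut-2-enyl acetate
Conditions: SeO2 (cat.), t-BuOOH, CH2Cl2, 0 °C to rt
Reagents that add atoms: tert-butyl hydroperoxide, CC(C)(C)OO
Why: Allylic oxidation with catalytic SeO2 (ene reaction, then [2,3]-sigmatropic shift) attacks the methyl group trans to the CH2OAc chain, so the E-allylic alcohol is expected; this geometry later becomes the C2 configuration.

Step 2
Reactants: 2 (E)-4-hydroxy-3-methylbut-2-enyl acetate
Product: 3 (E)-4-(tert-butyldimethylsilyloxy)-3-methylbut-2-enyl acetate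
Conditions: TBSCl, imidazole, CH2Cl2, rt
Reagents that add atoms: tert-butyldimethylsilyl chloride, CC(C)(C)[Si](C)(C)Cl
Why: Standard silylation of a primary allylic alcohol; the TBS ether should survive every step up to step 18.

Step 3
Reactants: 3 (E)-4-(tert-butyldimethylsilyloxy)-3-methylbut-2-enyl acetate
Product: 4 (E)-4-(tert-butyldimethylsilyloxy)-3-methylbut-2-en-1-ol
Conditions: K2CO3 (cat.), MeOH, 0 °C
Reagents that add atoms: none
Why: Base-catalysed methanolysis (transesterification) removes the acetate and leaves the silyl ether and the alkene geometry untouched.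

Step 4
Reactants: 4 (E)-4-(tert-butyldimethylsilyloxy)-3-methylbut-2-en-1-ol
Product: 5 (E)-4-(tert-butyldimethylsilyloxy)-3-methylbut-2-enal
Conditions: MnO2, CH2Cl2, rt
Reagents that add atoms: none
Why: MnO2 oxidises allylic alcohols to enals under neutral conditions, so the E geometry and the silyl ether are kept.

Step 5
Reactants: 6 methyl acetate
Product: 7 1-(tert-butyldimethylsilyloxy)-1-methoxyethene
Conditions: LiN(iPr)2, THF, −78 °C; TBSCl, DMPU, −78 °C to rt
Reagents that add atoms: tert-butyldimethylsilyl chloride, CC(C)(C)[Si](C)(C)Cl
Why: Kinetic ester enolate formation and O-silylation in the presence of DMPU give the ketene silyl acetal, the acetate nucleophile for the Mukaiyama–Michael reaction.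

Step 6
Reactants: 8 (R)-carvone; 7 1-(tert-butyldimethylsilyloxy)-1-methoxyethene
Product: 10 methyl 2-[2-methyl-3-oxo-5-(prop-1-en-2-yl)cyclohexyl]acetate (side chain trans to isopropenyl; α-methyl epimers), via TBS enol ether 9 (not isolated)
Conditions: Ph3CSbCl6 (5 mol %), CH2Cl2, −78 °C; then 1 M HCl, THF, rt
Reagents that add atoms: none
Why: In this Mukaiyama–Michael addition catalysed by the trityl salt, the nucleophile attacks C8a axially and anti to the equatorial isopropenyl group of 8, which sets C8a in the absolute sense. Silyl transfer gives 9, which dilute acid hydrolyses; the α-carbon (future C4a) is an inconsequential epimer mixture.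

Step 7
Reactants: 10 methyl 2-[2-methyl-3-oxo-5-(prop-1-en-2-yl)cyclohexyl]acetate
Product: 12 methyl 2-[(1S)-2-methyl-3-oxocyclohexyl]acetate (α-methyl epimers), via methoxy hydroperoxide 11 (not isolated)
Conditions: O3, MeOH, −78 °C; then FeSO4·7H2O, PhSH, −78 °C to rt
Reagents that add atoms: none
Why: This is a hydrodealkenylation: ozonolysis in methanol turns the only C=C bond into 11, and single-electron reduction by divalent iron gives an alkoxy radical that fragments by β-scission. The secondary C7 radical then takes hydrogen from PhSH. The control group leaves while no other alkene is present, and C8a is untouched.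

Step 8
Reactants: 12 methyl 2-[(1S)-2-methyl-3-oxocyclohexyl]acetate
Product: 13 methyl 2-[(1S)-2-methyl-3-(trimethylsilyloxy)cyclohex-2-en-1-yl]acetate
Conditions: Me3SiCl, NaI, Et3N, MeCN, rt
Reagents that add atoms: chlorotrimethylsilane, C[Si](C)(C)Cl
Why: Silyl enol ether formation with Me3SiI made in situ runs under equilibrating conditions and favours the tetrasubstituted C4a=C5 isomer, in which both α-methyl epimers converge. The ester is not enolised by Et3N.

Step 9
Reactants: 13 methyl 2-[(1S)-2-methyl-3-(trimethylsilyloxy)cyclohex-2-en-1-yl]acetate; 5 (E)-4-(tert-butyldimethylsilyloxy)-3-methylbut-2-enal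
Product: 16 methyl 2-{2-[(E)-4-(tert-butyldimethylsilyloxy)-1-hydroxy-3-methylbut-2-enyl]-2-methyl-3-oxocyclohexyl}acetate (hydroxyalkenyl group trans to the acetate arm), via dibutylboron enolate 14 (not isolated), via boron aldolate 15 (not isolated)
Conditions: Bu2BOTf, CH2Cl2, −78 to 0 °C; 5, −78 °C; then H2O2, pH 7 buffer, MeOH, 0 °C
Reagents that add atoms: none
Why: Silicon–boron exchange gives the regiodefined enolate 14 without any base or nucleophile that would touch the ester. The boron aldol reaction then passes through a Zimmerman–Traxler chair with the alkenyl group equatorial. The ring-locked E(O)-enolate gives the anti relation (C4–O anti to C8a, syn to the methyl), which is the axial-alkenyl epimer after lactonisation, and attack anti to the pseudoaxial CH2CO2Me arm sets quaternary C4a.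

Step 10
Reactants: 16 aldol adduct
Product: 17 trans-fused 1-[(E)-3-(tert-butyldimethylsilyloxy)-2-methylprop-1-enyl]-8a-methylhexahydroisochromane-3,8-dione (alkenyl β and axial; angular methyl α)
Conditions: pyridinium p-toluenesulfonate (cat.), PhH, 70 °C
Reagents that add atoms: none
Why: In this acid-catalysed lactonisation the C4 hydroxyl and the CH2CO2Me arm are trans-diequatorial on ring A, which suits a chair δ-lactone, and loss of MeOH drives the closure. Acylation of the aldol oxygen also blocks retro-aldol cleavage, and no stereocentre is touched.

Step 11
Reactants: 17 keto lactone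
Product: 18 C5 enol triflate of 17 (C5=C6)
Conditions: KN(SiMe3)2, THF, −78 °C; N-(5-chloropyridin-2-yl)bis(trifluoromethanesulfonimide), −78 °C
Reagents that add atoms: N-(5-chloropyridin-2-yl)bis(trifluoromethanesulfonimide), FC(F)(F)S(=O)(=O)N(c1ccc(Cl)cn1)S(=O)(=O)C(F)(F)F
Why: C4a is quaternary, so the ketone can enolise only towards C6, and kinetic deprotonation followed by O-sulfonylation gives the enol triflate regiospecifically. The unhindered ketone α-CH2 is expected to be deprotonated faster than the lactone α-CH2.

Step 12
Reactants: 18 enol triflate
Product: 19 trans-fused 1-[(E)-3-(tert-butyldimethylsilyloxy)-2-methylprop-1-enyl]-8,8a-dimethyl-1,4,4a,5,6,8a-hexahydroisochromen-3-one (alkenyl β and axial; angular methyl α)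
Conditions: MeMgBr, Fe(acac)3 (5 mol %), THF–NMP, −30 °C
Reagents that add atoms: methylmagnesium bromide, C[Mg]Br
Why: Iron-catalysed cross-coupling of an alkenyl triflate with a Grignard reagent is fast at low temperature and should outrun addition of MeMgBr to the lactone. It also avoids cuprates and zerovalent palladium, both of which could open the allylic C4–O bond.

Step 13
Reactants: 19 alkenyl lactone
Product: 22 2-(tert-butyldimethylsilyloxymethyl)-2,4a,5-trimethyl-1,2,4a,7,8,8a-hexahydronaphthalene-1-carboxylic acid (1-CO2H α; 2-CH3 β; 4a-CH3 α; 8a-H β), via silyl ketene acetal 20 (not isolated), via trimethylsilyl ester 21 (not isolated)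
Conditions: LiN(iPr)2, Me3SiCl, THF, −78 °C to rt; solvent change to PhMe, 110 °C; then 1 M HCl, THF, rt
Reagents that add atoms: none
Why: LiN(iPr)2 removes one of the only acidic protons (C1–H2) and Me3SiCl traps the enolate on oxygen, so 20 contains the array C1=C(OSi)–O–C4–C3=C2 and on heating undergoes a concerted suprafacial [3,3] shift, the lactone version of the Ireland–Claisen rearrangement, which is known to turn alkenyl lactones into cycloalkenecarboxylic acids. Ring B closes by C1–C2 bond formation across the lactone while C4–O breaks, so a six-membered lactone is exchanged for a six-membered carbocycle through a bridged, bicyclo[2.2.2]octane-like boat, a chair being impossible because the ketene acetal double bond is endocyclic. The trans fusion demands a torsion of similar size about C4a–C8a in 19, in a twisted form of this boat and in 22, so ring A need not distort much. At C1, the β-axial alkenyl group can reach only the β face, which pushes the carboxyl carbon to the α face, syn to the angular methyl. At C2, the bond forms on the alkene face from which oxygen leaves, with C4a s-cis to C2 as the new ring requires, so the E geometry places the methyl (cis to C4) on the β face and CH2OTBS on the α face. Both new centres thus follow from C4 and the alkene geometry without external control. The step needs O- rather than C-silylation, which the branched β-carbon C8a and the in situ quench favour, and it needs C5=C6 to stay out, which is assured because that alkene belongs to no allyl vinyl ether unit. Dilute acid then hydrolyses silyl ester 21 and leaves the primary TBS ether.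

Step 14
Reactants: 22 acid
Product: 23 [2-(tert-butyldimethylsilyloxymethyl)-2,4a,5-trimethyl-1,2,4a,7,8,8a-hexahydronaphthalen-1-yl]methanol
Conditions: LiAlH4, THF, 0 °C to reflux
Reagents that add atoms: none
Why: LiAlH4 reduces the carboxylic acid, while the isolated alkenes and the silyl ether are inert. The carboxylate does not enolise, so C1 is kept.

Step 15
Reactants: 23 primary alcohol
Product: 24 methanesulfonate of 23
Conditions: MsCl, Et3N, CH2Cl2, 0 °C
Reagents that add atoms: methanesulfonyl chloride, CS(=O)(=O)Cl
Why: Sulfonylation through the sulfene is insensitive to steric hindrance at the carbinol carbon and activates the axial CH2OH for hydride displacement.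

Step 16
Reactants: 24 mesylate
Product: 25 tert-butyldimethylsilyl ether of (1,2,4a,5-tetramethyl-1,2,4a,7,8,8a-hexahydronaphthalen-2-yl)methanol
Conditions: LiBHEt3, THF, reflux
Reagents that add atoms: none
Why: This is an SN2 displacement of a primary sulfonate by the very nucleophilic LiBHEt3, the usual choice for β-branched hindered sulfonates. The former carboxyl carbon becomes the axial C1 methyl without touching C1.

Step 17
Reactants: 25 diene silyl ether
Product: 26 tert-butyldimethylsilyl ether of (1,2,4a,5-tetramethyl-1,2,3,4,4a,7,8,8a-octahydronaphthalen-2-yl)methanol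
Conditions: TsNHNH2, NaOAc, DME–H2O, reflux
Reagents that add atoms: none
Why: Diimide transfers H2 in a concerted syn fashion and responds strongly to the degree of substitution, so the cis-disubstituted C3=C4 bond should be reduced ahead of the trisubstituted C5=C6 bond. No stereocentre is formed.

Step 18
Reactants: 26 silyl ether
Product: 27 (1,2,4a,5-tetramethyl-1,2,3,4,4a,7,8,8a-octahydronaphthalen-2-yl)methanol
Conditions: Bu4NF, THF, rt to 50 °C
Reagents that add atoms: none
Why: Fluoride-induced desilylation; nothing else in the hydrocarbon skeleton can react.

Step 19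
Reactants: 27 neopentyl alcohol
Product: 28 1,2,4a,5-tetramethyl-1,2,3,4,4a,7,8,8a-octahydronaphthalene-2-carbaldehyde
Conditions: 1,1,1-triacetoxy-1,1-dihydro-1,2-benziodoxol-3(1H)-one, CH2Cl2, rt
Reagents that add atoms: none
Why: Periodinane oxidation of a primary alcohol stops at the aldehyde and spares the alkene. The aldehyde has no α-hydrogen, so C2 cannot epimerise.

Step 20
Reactants: 28 aldehyde
Product: 29 2-ethenyl-1,2,4a,5-tetramethyl-1,2,3,4,4a,7,8,8a-octahydronaphthalene
Conditions: Ph3PCH3Br, KOtBu, THF, 0 °C to rt
Reagents that add atoms: methyltriphenylphosphonium bromide, C[P+](c1ccccc1)(c1ccccc1)c1ccccc1.[Br-]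
Why: Wittig methylenation with the small, reactive unstabilised ylide works on hindered non-enolisable aldehydes. It brings in the carbon that becomes C5′.

Step 21
Reactants: 30 methyl 4-bromofuran-2-carboxylate
Product: 31 methyl 4-methoxyfuran-2-carboxylate
Conditions: NaOMe, CuBr (10 mol %), MeOH–DMF, 110 °C
Reagents that add atoms: sodium methoxide, C[O-].[Na+]
Why: Ullmann-type copper-catalysed replacement of the β-bromine by methoxide; the ester can only exchange OMe for OMe.

Step 22
Reactants: 31 methyl 4-methoxyfuran-2-carboxylate
Product: 32 methyl 5-bromo-4-methoxyfuran-2-carboxylate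
Conditions: NBS, MeCN, 0 °C
Reagents that add atoms: N-bromosuccinimide, O=C1CCC(=O)N1Br
Why: Electrophilic aromatic bromination goes to the free α-position C5, which is also ortho to the methoxy donor.

Step 23
Reactants: 29 vinyl decalin; 32 methyl 5-bromo-4-methoxyfuran-2-carboxylate
Product: 34 methyl 4-methoxy-5-[2-(1,2,4a,5-tetramethyl-1,2,3,4,4a,7,8,8a-octahydronaphthalen-2-yl)ethyl]furan-2-carboxylate, via B-alkyl-9-BBN 33 (not isolated)
Conditions: 9-BBN-H, THF, rt; then 32, PdCl2(dppf) (5 mol %), Cs2CO3, DMF–H2O, 50 °C
Reagents that add atoms: none
Why: 9-BBN-H adds only to the monosubstituted vinyl group (anti-Markovnikov) and leaves the hindered trisubstituted alkene. The B-alkyl Suzuki–Miyaura coupling then forms the C5′–C4′ bond and avoids any substitution at the neopentyl link carbon.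

Step 24
Reactants: 34 furan
Product: 36 methyl (3E)-4-methoxy-2,5-dioxo-7-(1,2,4a,5-tetramethyl-1,2,3,4,4a,7,8,8a-octahydronaphthalen-2-yl)hept-3-enoate (the two keto groups cis on the double bond), via furan endoperoxide 35 (not isolated)
Conditions: O2, 5,10,15,20-tetraphenylporphyrin (cat.), visible light, CH2Cl2, −78 °C; then Me2S, −78 °C to rt
Reagents that add atoms: dioxygen, O=O
Why: The [4+2] cycloaddition of singlet oxygen to the alkyl- and methoxy-substituted furan should be much faster than a Schenck ene reaction at the hindered C5=C6 alkene. Me2S reduces 35 to the enedione, so the cis relation of C1′ and C4′ needed for ring closure comes from the furan.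

Step 25
Reactants: 36 cis-enedione keto ester
Product: 37 dysidenone B
Conditions: Cu(OTf)2 (10 mol %), (R,R)-2,2′-(propane-2,2-diyl)bis(4-tert-butyl-4,5-dihydrooxazole) (11 mol %), 2,6-dimethylpyridine (20 mol %), 4 Å molecular sieves, CH2Cl2, −20 °C
Reagents that add atoms: none
Why: Proposed new method: the 1,2-dicarbonyl unit of 36 should bind in two-point fashion to the square-planar divalent copper bis(oxazoline) complex, which makes C1′ the most electrophilic site and shields its Si face, while the weak pyridine base helps the C4′ ketone to enolise towards its only α-CH2, so that C5′ attacks the Re face of C1′ (1′R); the closest known reaction types are the copper bis(oxazoline)-catalysed aldol additions to pyruvate esters and the base-induced aldol closure of furan-derived cis-enediones to 4-hydroxycyclopentenones. C5′ is set in the same event, because the closure resembles the conrotatory 4π step of the Piancatelli rearrangement and, with the link CH2 and the carbonyl oxygen both pointing outward, places OH and CH2 trans (5′S). The near-neutral medium is chosen so that neither retro-aldol cleavage nor C5′ epimerisation follows.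

## Compound list

1 | 3-methylbut-2-enyl acetate | CC(C)=CCOC(C)=O | starting material
2 | (E)-4-hydroxy-3-methylbut-2-enyl acetate | OC/C(C)=C/COC(C)=O | intermediate
3 | (E)-4-(tert-butyldimethylsilyloxy)-3-methylbut-2-enyl acetate | CC(C)(C)[Si](C)(C)OC/C(C)=C/COC(C)=O | intermediate
4 | (E)-4-(tert-butyldimethylsilyloxy)-3-methylbut-2-en-1-ol | CC(C)(C)[Si](C)(C)OC/C(C)=C/CO | intermediate
5 | (E)-4-(tert-butyldimethylsilyloxy)-3-methylbut-2-enal | CC(C)(C)[Si](C)(C)OC/C(C)=C/C=O | intermediate
6 | methyl acetate | COC(C)=O | starting material
7 | 1-(tert-butyldimethylsilyloxy)-1-methoxyethene | COC(=C)O[Si](C)(C)C(C)(C)C | intermediate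
8 | (R)-carvone, (5R)-2-methyl-5-(prop-1-en-2-yl)cyclohex-2-en-1-one | CC1=CC[C@H](CC1=O)C(C)=C | starting material
9 | TBS enol ether of 10 (C4a=C5; acetate arm trans to isopropenyl) | COC(=O)C[C@@H]1C[C@@H](C(C)=C)CC(O[Si](C)(C)C(C)(C)C)=C1C | intermediate
10 | methyl 2-[2-methyl-3-oxo-5-(prop-1-en-2-yl)cyclohexyl]acetate (arm trans to isopropenyl; α-methyl epimers) | COC(=O)C[C@@H]1C[C@@H](C(C)=C)CC(=O)C1C | intermediate
11 | methyl 2-[5-(2-hydroperoxy-2-methoxypropan-2-yl)-2-methyl-3-oxocyclohexyl]acetate (peroxy carbon unassigned) | COC(=O)C[C@@H]1C[C@@H](C(C)(OC)OO)CC(=O)C1C | intermediate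
12 | methyl 2-[(1S)-2-methyl-3-oxocyclohexyl]acetate (α-methyl epimers) | COC(=O)C[C@@H]1CCCC(=O)C1C | intermediate
13 | methyl 2-[(1S)-2-methyl-3-(trimethylsilyloxy)cyclohex-2-en-1-yl]acetate | COC(=O)C[C@@H]1CCCC(O[Si](C)(C)C)=C1C | intermediate
14 | dibutylboron enolate corresponding to 13 | COC(=O)C[C@@H]1CCCC(OB(CCCC)CCCC)=C1C | intermediate
15 | O-dibutylboryl derivative of 16 | CC(C)(C)[Si](C)(C)OC/C(C)=C/[C@@H](OB(CCCC)CCCC)[C@]1(C)C(=O)CCC[C@H]1CC(=O)OC | intermediate
16 | aldol adduct (hydroxyalkenyl group trans to the acetate arm; C4–OH syn to the C4a methyl in the zigzag projection) | CC(C)(C)[Si](C)(C)OC/C(C)=C/[C@@H](O)[C@]1(C)C(=O)CCC[C@H]1CC(=O)OC | intermediate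
17 | trans-fused keto lactone (alkenyl β, axial; angular methyl α) | CC(C)(C)[Si](C)(C)OC/C(C)=C/[C@H]1OC(=O)C[C@@H]2CCCC(=O)[C@@]12C | intermediate
18 | C5 enol triflate of 17 | CC(C)(C)[Si](C)(C)OC/C(C)=C/[C@H]1OC(=O)C[C@@H]2CCC=C(OS(=O)(=O)C(F)(F)F)[C@@]12C | intermediate
19 | trans-fused 1-[(E)-3-(tert-butyldimethylsilyloxy)-2-methylprop-1-enyl]-8,8a-dimethyl-1,4,4a,5,6,8a-hexahydroisochromen-3-one | CC(C)(C)[Si](C)(C)OC/C(C)=C/[C@H]1OC(=O)C[C@@H]2CCC=C(C)[C@@]12C | intermediate
20 | trimethylsilyl ketene acetal of 19 | CC(C)(C)[Si](C)(C)OC/C(C)=C/[C@H]1OC(O[Si](C)(C)C)=C[C@@H]2CCC=C(C)[C@@]12C | intermediate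
21 | trimethylsilyl ester of 22 | CC(C)(C)[Si](C)(C)OC[C@@]1(C)C=C[C@]2(C)C(C)=CCC[C@H]2[C@H]1C(=O)O[Si](C)(C)C | intermediate
22 | 2-(tert-butyldimethylsilyloxymethyl)-2,4a,5-trimethyl-1,2,4a,7,8,8a-hexahydronaphthalene-1-carboxylic acid (1-CO2H α, 2-CH3 β, 4a-CH3 α, 8a-H β) | CC(C)(C)[Si](C)(C)OC[C@@]1(C)C=C[C@]2(C)C(C)=CCC[C@H]2[C@H]1C(=O)O | intermediate
23 | C1 hydroxymethyl compound | CC(C)(C)[Si](C)(C)OC[C@@]1(C)C=C[C@]2(C)C(C)=CCC[C@H]2[C@H]1CO | intermediate
24 | methanesulfonate of 23 | CC(C)(C)[Si](C)(C)OC[C@@]1(C)C=C[C@]2(C)C(C)=CCC[C@H]2[C@H]1COS(C)(=O)=O | intermediate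
25 | C1 methyl diene silyl ether (1-CH3 α, axial) | CC(C)(C)[Si](C)(C)OC[C@@]1(C)C=C[C@]2(C)C(C)=CCC[C@H]2[C@H]1C | intermediate
26 | C3–C4 saturated silyl ether | CC(C)(C)[Si](C)(C)OC[C@@]1(C)CC[C@]2(C)C(C)=CCC[C@H]2[C@H]1C | intermediate
27 | (1,2,4a,5-tetramethyl-1,2,3,4,4a,7,8,8a-octahydronaphthalen-2-yl)methanol | OC[C@@]1(C)CC[C@]2(C)C(C)=CCC[C@H]2[C@H]1C | intermediate
28 | corresponding C2 carbaldehyde | O=C[C@@]1(C)CC[C@]2(C)C(C)=CCC[C@H]2[C@H]1C | intermediate
29 | corresponding C2 vinyl compound | C=C[C@@]1(C)CC[C@]2(C)C(C)=CCC[C@H]2[C@H]1C | intermediate
30 | methyl 4-bromofuran-2-carboxylate | COC(=O)c1cc(Br)co1 | starting material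
31 | methyl 4-methoxyfuran-2-carboxylate | COC(=O)c1cc(OC)co1 | intermediate
32 | methyl 5-bromo-4-methoxyfuran-2-carboxylate | COC(=O)c1cc(OC)c(Br)o1 | intermediate
33 | 9-[2-(decalin-2-yl)ethyl]-9-borabicyclo[3.3.1]nonane | C1CC2CCCC(C1)B2CC[C@@]3(C)CC[C@]4(C)C(C)=CCC[C@H]4[C@H]3C | intermediate
34 | methyl 4-methoxy-5-[2-(decalin-2-yl)ethyl]furan-2-carboxylate | COC(=O)c1cc(OC)c(CC[C@@]2(C)CC[C@]3(C)C(C)=CCC[C@H]3[C@H]2C)o1 | intermediate
35 | furan endoperoxide (2,3,7-trioxabicyclo[2.2.1]hept-5-ene; bridgeheads unassigned) | COC(=O)C12C=C(OC)C(CC[C@@]3(C)CC[C@]4(C)C(C)=CCC[C@H]4[C@H]3C)(OO1)O2 | intermediate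
36 | methyl (3E)-4-methoxy-2,5-dioxo-7-(decalin-2-yl)hept-3-enoate (keto groups cis) | COC(=O)C(=O)/C=C(/OC)C(=O)CC[C@@]1(C)CC[C@]2(C)C(C)=CCC[C@H]2[C@H]1C | intermediate
37 | dysidenone B (1′R,5′S; OH and CH2 trans) | COC(=O)[C@@]1(O)C=C(OC)C(=O)[C@H]1C[C@@]1(C)CC[C@]2(C)C(C)=CCC[C@H]2[C@H]1C | target

## Step count and least certain steps

Total: 25 steps. The longest linear sequence is 19 steps: 1 → 5 (steps 1–4), then steps 9–20 and 23–25. The branch 6 → 13 (steps 5–8) has the same length.

**Step 25 (new method).**
- *What may go wrong:* an uncatalysed closure could compete with the copper-bound pathway and erode the facial selectivity at C1′. The α-methoxy enone could compete for the metal. The double bond could isomerise so that the chain no longer closes. The base could epimerise C5′ after closure, a real concern because the OH/CH2 trans arrangement is not clearly the more stable one.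
- *Fallback (known chemistry):* setting out from 36, or from the crude photooxygenation mixture of 34, Et3N in CH2Cl2 at 0 °C effects the established base-induced closure of furan-derived cis-enediones. External control is given up. Because the decalin is enantiopure, the isomers are diastereomers, and 37 is separated by chromatography from the ring C antipodal isomer 1′,5′-bis-epi-dysidenone B F1. F1 is returned to the equilibrium through retro-aldol opening to 36 with the same base and recycled. The route is rejoined at 37.

**Step 13 (key step).**
- *What may go wrong:* the shift may be slow, because it builds a quaternary carbon beside a neopentyl centre and must pass through a twisted boat on a trans-fused frame. At the temperature then required, the moisture- and acid-sensitive ketene acetal may revert to the lactone or suffer silyl migration to carbon.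
- *Fallback:* the thermally robust enol ether variant of the same disconnection. From 19, iBu2AlH (PhMe, −78 °C) gives the lactol F2. MsCl/Et3N eliminates it to the 2-alkenyl-3,4-dihydro-2H-pyran F3. F3 tolerates heating to about 200 °C (1,2-dichlorobenzene, base-washed sealed tube) for an aliphatic Claisen rearrangement of the same topology, giving the C1 carbaldehyde F4. Immediate NaBH4 reduction, before the axial aldehyde can epimerise, rejoins the route at 23.

**Step 9.**
- *What may go wrong:* silicon–boron exchange may be sluggish at the tetrasubstituted enol ether. The liberated silyl triflate may then promote an open, acyclic aldol pathway of unreacted 13, for which the C4 epimer with the equatorial alkenyl group is predicted, so selectivity at C4 would erode.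
- *Fallback:* the enolate is generated reductively. From 13, NBS (THF, −78 °C) gives the α-bromo ketone F5. SmI2 (2 equiv, THF, −78 °C) converts F5 regiospecifically into a trivalent samarium enolate, which tolerates the ester and adds to 5 through a chelated chair (Reformatsky-type aldol). The route is rejoined at 16.

**Step 11.**
- *What may go wrong:* the δ-lactone α-protons are close in acidity to those of the ketone, so competing lactone enolisation and sulfonylation, or proton exchange between the two sites, may lower chemoselectivity.
- *Fallback:* the ketone is converted before the lactone exists. From 16, 1-(trimethylsilyl)imidazole gives the C4 trimethylsilyl ether F6, which contains only a less acidic acyclic ester. The conditions of step 11 give the enol triflate F7, and those of step 12 the C5 methyl compound F8, now with no allylic ester present. Pyridinium p-toluenesulfonate in MeOH frees the hydroxy ester F9, which lactonises on warming in PhH. The route is rejoined at 19.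

**Step 17.**
- *What may go wrong:* C3=C4 lies between two quaternary carbons, so diimide transfer may become slow enough for C5=C6 to be reduced as well, or for conversion to stall.
- *Fallback:* directed hydrogenation replaces undirected transfer. From 25, Bu4NF gives the homoallylic dienol F10. Its hydroxyl group binds [Ir(cod)(PCy3)(py)]PF6 (H2, CH2Cl2) and delivers hydrogen to the neighbouring C3=C4 bond in preference to the remote C5=C6 bond. The route is rejoined at 27.

## Further compounds

F1 | step 25 | 1′,5′-bis-epi-dysidenone B (1′S,5′R) | COC(=O)[C@]1(O)C=C(OC)C(=O)[C@@H]1C[C@@]1(C)CC[C@]2(C)C(C)=CCC[C@H]2[C@H]1C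
F2 | step 13 | lactol of 19 (anomeric carbon unassigned) | CC(C)(C)[Si](C)(C)OC/C(C)=C/[C@H]1OC(O)C[C@@H]2CCC=C(C)[C@@]12C
F3 | step 13 | trans-fused 2-alkenyl-3,4-dihydro-2H-pyran (cyclic enol ether of 19) | CC(C)(C)[Si](C)(C)OC/C(C)=C/[C@H]1OC=C[C@@H]2CCC=C(C)[C@@]12C
F4 | step 13 | C1 carbaldehyde corresponding to 22 (CHO α) | CC(C)(C)[Si](C)(C)OC[C@@]1(C)C=C[C@]2(C)C(C)=CCC[C@H]2[C@H]1C=O
F5 | step 9 | methyl 2-[(1S)-2-bromo-2-methyl-3-oxocyclohexyl]acetate (bromine-bearing carbon unassigned) | COC(=O)C[C@@H]1CCCC(=O)C1(C)Br
F6 | step 11 | C4 trimethylsilyl ether of 16 | CC(C)(C)[Si](C)(C)OC/C(C)=C/[C@@H](O[Si](C)(C)C)[C@]1(C)C(=O)CCC[C@H]1CC(=O)OC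
F7 | step 11 | C5 enol triflate of F6 | CC(C)(C)[Si](C)(C)OC/C(C)=C/[C@@H](O[Si](C)(C)C)[C@]1(C)C(OS(=O)(=O)C(F)(F)F)=CCC[C@H]1CC(=O)OC
F8 | step 11 | C5 methyl compound from F7 | CC(C)(C)[Si](C)(C)OC/C(C)=C/[C@@H](O[Si](C)(C)C)[C@]1(C)C(C)=CCC[C@H]1CC(=O)OC
F9 | step 11 | hydroxy ester (seco form of 19) | CC(C)(C)[Si](C)(C)OC/C(C)=C/[C@@H](O)[C@]1(C)C(C)=CCC[C@H]1CC(=O)OC
F10 | step 17 | (1,2,4a,5-tetramethyl-1,2,4a,7,8,8a-hexahydronaphthalen-2-yl)methanol | OC[C@@]1(C)C=C[C@]2(C)C(C)=CCC[C@H]2[C@H]1C
A1 | alternative 1 | (7E)-4,7,8-trimethyl-4-(triisopropylsilyloxymethyl)deca-1,7,9-trien-3-one (C4 configured as C2 of 37) | C=CC(=O)[C@@](C)(CO[Si](C(C)C)(C(C)C)C(C)C)CC/C(C)=C(C)/C=C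
A2 | alternative 1 | trans-fused 2,4a,5-trimethyl-2-(triisopropylsilyloxymethyl)-3,4,4a,7,8,8a-hexahydronaphthalen-1(2H)-one | CC(C)[Si](C(C)C)(C(C)C)OC[C@@]1(C)CC[C@]2(C)C(C)=CCC[C@H]2C1=O
A3 | alternative 2 | methyl 2-[(E)-2-(decalin-2-yl)ethenyl]-4-methoxy-5-oxo-5-(phenylselanyl)-2-(triethylsilyloxy)pent-3-enoate (C1′ and the selenoester carbon cis) | COC(=O)[C@@](O[Si](CC)(CC)CC)(/C=C(/OC)C(=O)[Se]c1ccccc1)/C=C/[C@@]1(C)CC[C@]2(C)C(C)=CCC[C@H]2[C@H]1C
A4 | alternative 2 | O-triethylsilyl dysidenone B | COC(=O)[C@@]1(O[Si](CC)(CC)CC)C=C(OC)C(=O)[C@H]1C[C@@]1(C)CC[C@]2(C)C(C)=CCC[C@H]2[C@H]1C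
A5 | alternative 3 | 3-[5-bromo-3-(tert-butyldimethylsilyloxymethyl)-3-methylpentan-2-yl]-2-methylphenol (chain centres as C1 and C2 of 37) | CC(C)(C)[Si](C)(C)OC[C@@](C)(CCBr)[C@H](C)c1cccc(O)c1C
A6 | alternative 3 | 1,2,4a-trimethyl-2-(tert-butyldimethylsilyloxymethyl)-2,3,4,4a-tetrahydronaphthalen-5(1H)-one | CC(C)(C)[Si](C)(C)OC[C@@]1(C)CC[C@]2(C)C(=O)C=CC=C2[C@H]1C
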